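**Analysis of the target**

The target is 3-(3,4-dihydroxy-5-methoxyphenyl)propyl octadecanoate. It has one benzene ring: C1 carries a saturated three-carbon chain whose terminal oxygen is acylated by stearic acid, C3 and C4 carry free hydroxyls, C5 a methoxy group, and C2 and C6 hydrogen. There is no stereocentre and no alkene geometry, so nothing stereochemical has to be set or preserved. Two groups are sensitive. The electron-rich 3-methoxycatechol is oxidised to the ortho-quinone by air in basic medium or by excess oxidant. The unactivated primary alkyl ester does not survive organolithium reagents, hydride or hot hydroxide. The carbon skeleton is simple; the difficulty is the 3,4,5-trioxygenated array, where two adjacent free hydroxyls must sit beside one methyl ether without a statistical methylation, and the catechol must be released at the end under conditions the ester tolerates. The plan rests on the C3–C4 bond of the ring: it carries two identical heteroatoms and is flanked at C5 by the methoxy group, which is the pattern left when an element–element bond adds across a C3–C4 aryne with the methoxy neighbour already in place. With boron as that element, both oxygens arrive masked under neutral conditions and one mild oxidation releases them; because both aryne termini receive the same atom, the usual regiochemical question of 3-methoxyaryne additions does not arise.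

**Retrosynthetic reasoning**

Target 18 to bis-boronate 17. The C3–O and C4–O bonds are traced back to C3–B and C4–B bonds. Oxidation of an arylboronate to a phenol is mild, needs no strong base, and allows the air-sensitive catechol to appear only in the last operation. Compound 17 is a stable, chromatographable stand-in for the catechol, so no catechol protecting group is needed.

Bis-boronate 17 to silylaryl triflate 14 and diboron 15. Both C–B bonds are cut at once, leading back to aryne 16 and the B–B bond of 15. The cut is made here because it is the only place in the ring where two adjacent identical substituents can come from one reagent, and it leaves the methyl ether untouched. The forward reaction must release 16 slowly from 14 and have a platinum catalyst deliver both boryl groups before the aryne oligomerises.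

Ester 14 to alcohol 12 and stearoyl chloride 13, and 12 to silyl ether 11. The acyl C–O bond is cut late, after all organolithium chemistry, because the ester would not survive lithiation. It is placed before the aryne step so that the diboration is run on the fully assembled chain. The chain oxygen therefore travels as a silyl ether, which must be removed from 11 with acid, since a fluoride source would strip the aryl silane and trigger the aryne prematurely.

Triflate 11 to carbamate 9 (through phenol 10), and 9 to carbamate 5 (through 6, 7 and 8). The O–S bond and the aryl C–Si bond are cut. The silicon must sit on the one ring carbon between the two oxygens, and that carbon is the site at which a carbamate and a methoxy group cooperate in directed ortho-metalation. The same carbamate oxygen then becomes the triflate leaving group, so one functional group serves as director, protecting group and leaving-group precursor.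

Carbamate 5 to phenol 4, and 4 to allyl silyl ether 1 and bromophenol 2 (through alkylborane 3). The aryl–CH2 bond is cut as an sp2–sp3 cross-coupling. Compound 2 already holds hydroxyl, methoxy and the coupling site in the required 1,3,5-relationship. Compound 1 delivers all three chain carbons with the oxygen already protected, so no separate differentiation of phenol and chain alcohol is needed. A three-step aldehyde homologation is thereby replaced by one operation.

**Alternatives that were turned down**

Alternative 1: The benzene ring is built from acyclic pieces by a Michael–Claisen annulation. The sodium enolate of dimethyl malonate A3 adds to the chain-bearing β-carbon of enone A2. The ketone enolate on the benzyloxymethyl side then attacks a malonate ester and closes the six-membered ring to give dioxo ester A1. Loss of the methoxycarbonyl group gives the symmetrical dione A4, which can be converted unambiguously into its mono methyl enol ether, dehydrogenated to the arene and debenzylated.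
- For: cheap reagents, no cryogenic or precious-metal step, and the chain is placed para to the central oxygen by construction. The methyl ether is introduced without statistics.
- Against: four operations follow the key step. Two of them are harsh for this substrate: removing the methoxycarbonyl group beside a stearate that is also an ester, and oxidatively aromatising a ring that carries a benzyl ether and benzylic hydrogens. Enone A2 also needs its own multi-step preparation, so the sequence is unlikely to be shorter than ten steps.
- Comparison: this route is at least as good on reagent cost and scalability. The chosen route offers a key-step product that is one mild step from the target and an oxidation-level change confined to boron.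

Alternative 2: The side chain is cut between the benzylic carbon and its neighbour. 3,4-Dihydroxy-5-methoxybenzaldehyde A8 is benzylated and converted into dithiane A6. The lithiated dithiane opens oxirane A7 and the alkoxide is trapped with 13 to give A5. Reductive removal of the dithiane and hydrogenolysis of the benzyl ethers then give 18.
- For: A8 already contains the complete oxygen pattern, the key step forms the C–C and the ester C–O bond in one flask, and the whole sequence is about five steps. On step count and on the certainty of each bond formation this alternative is stronger than the chosen route.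
- Against: the differentiated catechol is bought, not made. Two benzyl ethers and the dithiane must all be removed reductively at the end, with a large excess of a nickel desulfurising agent or with sulfur traces poisoning a hydrogenolysis catalyst. A7 is a toxic gas.
- Comparison: the chosen strategy offers construction of the hydroxyl/hydroxyl/methoxy array from a simple 1,3-dioxygenated arene, no catechol protecting group, and release of the catechol from a purifiable bis-boronate by one oxidation.

Alternative 3: The ring is made by benzannulation of cyclobutenone A10 with di-tert-butoxyethyne A11. Thermal four-electron opening of A10 gives a vinylketene, which adds A11 by (2+2) cycloaddition. Four-electron opening and six-electron closure then give phenol A9, whose single free hydroxyl is the one to be methylated before acid removes the two tert-butyl groups.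
- For: the three oxygens are differentiated by construction, the conditions are neutral and tolerate the ester, and the route is convergent. On the logic of differentiation this plan equals the chosen one.
- Against: neither A10 nor A11 is a shelf compound, and A11 loses isobutene at temperatures close to those the benzannulation needs. Two steps remain after the key step, and acid cleavage of tert-butyl ethers on so electron-rich a ring invites ring tert-butylation.
- Comparison: the chosen route uses only commercial building blocks and a catalytic key step with a close precedent, and ends one step after it.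

Key step: step 7

Remark on the chemistry: compounds 1, 2, 13 and 15 are taken as commercial. The chain oxygen is carried as a tert-butyldimethylsilyl ether through the lithiation and is exchanged for the stearate only afterwards.

**Route**

Step 1
Reactants: 1 allyloxy-tert-butyldimethylsilane; 2 3-bromo-5-methoxyphenol
Product: 4 3-{3-[(tert-butyldimethylsilyl)oxy]propyl}-5-methoxyphenol, via alkylborane 3 (not isolated)
Conditions: 1, 9-BBN, THF, 0 °C to rt; then 2, Pd(dppf)Cl2 (cat.), aq K3PO4 (excess), THF/DMF, 60 °C
Reagents that add atoms: none
Why: Anti-Markovnikov hydroboration of the terminal alkene gives the primary alkylborane, which undergoes B-alkyl Suzuki–Miyaura coupling with the aryl bromide; excess phosphate forms the borate and carries the phenol as phenoxide, and the wide-bite-angle ligand favours reductive elimination over β-hydride elimination.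

Step 2
Reactants: 4 3-{3-[(tert-butyldimethylsilyl)oxy]propyl}-5-methoxyphenol
Product: 5 3-{3-[(tert-butyldimethylsilyl)oxy]propyl}-5-methoxyphenyl N-isopropylcarbamate
Conditions: i-PrNCO, Et3N (cat.), CH2Cl2, rt
Reagents that add atoms: isopropyl isocyanate, CC(C)N=C=O
Why: Amine-catalysed addition of the phenol to the isocyanate gives the aryl carbamate, which serves as the metalation director and later as the precursor of the leaving group.

Step 3
Reactants: 5 3-{3-[(tert-butyldimethylsilyl)oxy]propyl}-5-methoxyphenyl N-isopropylcarbamate
Product: 9 5-{3-[(tert-butyldimethylsilyl)oxy]propyl}-3-methoxy-2-(trimethylsilyl)phenyl N-isopropylcarbamate, via N-silyl carbamate 6 (not isolated), via aryllithium 7 (not isolated), via N-silyl arylsilane 8 (not isolated)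
Conditions: TBSOTf, TMEDA, Et2O, 0 °C to rt; n-BuLi, TMEDA, −78 °C; TMSCl, −78 °C to rt; cold aq NaHSO4 work-up
Reagents that add atoms: chlorotrimethylsilane, C[Si](C)(C)Cl
Why: Transient N-silylation masks the N–H, after which directed ortho-metalation occurs at the ring carbon flanked by the carbamate and methoxy oxygens, where both directors cooperate; the aryllithium is silylated and the N-silyl group falls off on aqueous work-up, while the alkyl silyl ether is inert to n-BuLi at −78 °C.

Step 4
Reactants: 9 5-{3-[(tert-butyldimethylsilyl)oxy]propyl}-3-methoxy-2-(trimethylsilyl)phenyl N-isopropylcarbamate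
Product: 11 5-{3-[(tert-butyldimethylsilyl)oxy]propyl}-3-methoxy-2-(trimethylsilyl)phenyl trifluoromethanesulfonate, via silylphenol 10 (not isolated)
Conditions: DBU, Et2NH, MeCN, 40 °C; then PhNTf2, rt
Reagents that add atoms: N-phenylbis(trifluoromethanesulfonimide), O=S(=O)(N(c1ccccc1)S(=O)(=O)C(F)(F)F)C(F)(F)F
Why: DBU deprotonates the N–H carbamate, which fragments by an E1cB pathway to the phenoxide and isopropyl isocyanate (scavenged by Et2NH as a urea); the phenoxide is triflated in the same flask by the mild triflimide reagent.

Step 5
Reactants: 11 5-{3-[(tert-butyldimethylsilyl)oxy]propyl}-3-methoxy-2-(trimethylsilyl)phenyl trifluoromethanesulfonate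
Product: 12 5-(3-hydroxypropyl)-3-methoxy-2-(trimethylsilyl)phenyl trifluoromethanesulfonate
Conditions: camphorsulfonic acid (cat.), MeOH/CH2Cl2, 0 °C to rt
Reagents that add atoms: none
Why: Acid-catalysed methanolysis removes the primary alkyl silyl ether; fluoride is avoided because it would cleave the aryl–silicon bond and release the aryne, whereas the aryl silane, deactivated by the adjacent triflate, should resist ipso-protonation under catalytic acid at low temperature.

Step 6
Reactants: 12 5-(3-hydroxypropyl)-3-methoxy-2-(trimethylsilyl)phenyl trifluoromethanesulfonate; 13 stearoyl chloride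
Product: 14 3-{3-methoxy-5-[(trifluoromethanesulfonyl)oxy]-4-(trimethylsilyl)phenyl}propyl octadecanoate
Conditions: 13, Et3N, DMAP (cat.), CH2Cl2, 0 °C to rt
Reagents that add atoms: none
Why: DMAP-catalysed acylation of the primary alcohol by the acid chloride; the aryl triflate and aryl silane are inert to these conditions.

Step 7
Reactants: 14 3-{3-methoxy-5-[(trifluoromethanesulfonyl)oxy]-4-(trimethylsilyl)phenyl}propyl octadecanoate; 15 bis(pinacolato)diboron
Product: 17 3-[3-methoxy-4,5-bis(4,4,5,5-tetramethyl-1,3,2-dioxaborolan-2-yl)phenyl]propyl octadecanoate, via aryne 16 (not isolated)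
Conditions: 15 (excess), Pt(dba)2 (cat.), 1-adamantyl isocyanide (cat.), KF, 18-crown-6, DME, 80 °C
Reagents that add atoms: none
Why: Fluoride, solubilised by the crown ether, attacks the trimethylsilyl group of 14 and the aryl anion expels the neighbouring triflate, releasing aryne 16 with its triple bond between the carbons that become C4 and C3 of the target and the methoxy group on the adjacent C5. Zerovalent platinum carrying the isocyanide adds oxidatively into the B–B bond of 15 to give a cis-bis(boryl) complex of divalent platinum; the strained triple bond inserts into one Pt–B bond and C–B reductive elimination forms the second C–B bond and returns zerovalent platinum. The closest known reaction type is the platinum-catalysed cis-diboration of alkynes, which has been extended to arynes released from 2-silylaryl triflates under this fluoride and crown ether regime. No ring is closed and no stereocentre is formed. Only chemoselectivity is required: capture by the bis(boryl)platinum species must outrun aryne oligomerisation, metal-mediated cyclotrimerisation and fluoride addition, which slow aryne release from sparingly soluble KF and an excess of 15 should secure. Regiochemistry is irrelevant, because the methoxy group would steer a nucleophile to C3 but both termini receive boron. Apart from fluoride the medium is neutral, so the stearate and the methyl ether should be untouched.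

Step 8
Reactants: 17 3-[3-methoxy-4,5-bis(4,4,5,5-tetramethyl-1,3,2-dioxaborolan-2-yl)phenyl]propyl octadecanoate
Product: 18 3-(3,4-dihydroxy-5-methoxyphenyl)propyl octadecanoate
Conditions: NaBO3·4H2O, THF/H2O, rt, argon; aq NH4Cl/Na2S2O3 work-up
Reagents that add atoms: sodium perborate, [Na+].[O-]OB=O
Why: Boronate oxidation: the peroxide oxygen adds to boron, the aryl group migrates from boron to oxygen and the borate ester hydrolyses, twice over; perborate is mild enough at room temperature that the unactivated ester should survive, and exclusion of air with a reductive quench protects the catechol.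

**Compound list**

1 | allyloxy-tert-butyldimethylsilane | C=CCO[Si](C)(C)C(C)(C)C | starting material
2 | 3-bromo-5-methoxyphenol | COc1cc(O)cc(Br)c1 | starting material
3 | 9-{3-[(tert-butyldimethylsilyl)oxy]propyl}-9-borabicyclo[3.3.1]nonane | CC(C)(C)[Si](C)(C)OCCCB1C2CCCC1CCC2 | intermediate
4 | 3-{3-[(tert-butyldimethylsilyl)oxy]propyl}-5-methoxyphenol | COc1cc(O)cc(CCCO[Si](C)(C)C(C)(C)C)c1 | intermediate
5 | 3-{3-[(tert-butyldimethylsilyl)oxy]propyl}-5-methoxyphenyl N-isopropylcarbamate | COc1cc(OC(=O)NC(C)C)cc(CCCO[Si](C)(C)C(C)(C)C)c1 | intermediate
6 | 3-{3-[(tert-butyldimethylsilyl)oxy]propyl}-5-methoxyphenyl N-(tert-butyldimethylsilyl)-N-isopropylcarbamate | COc1cc(OC(=O)N(C(C)C)[Si](C)(C)C(C)(C)C)cc(CCCO[Si](C)(C)C(C)(C)C)c1 | intermediate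
7 | 2-lithio derivative of 6 (lithium on the ring carbon between the carbamate and methoxy oxygens) | COc1cc(CCCO[Si](C)(C)C(C)(C)C)cc(OC(=O)N(C(C)C)[Si](C)(C)C(C)(C)C)c1[Li] | intermediate
8 | 5-{3-[(tert-butyldimethylsilyl)oxy]propyl}-3-methoxy-2-(trimethylsilyl)phenyl N-(tert-butyldimethylsilyl)-N-isopropylcarbamate | COc1cc(CCCO[Si](C)(C)C(C)(C)C)cc(OC(=O)N(C(C)C)[Si](C)(C)C(C)(C)C)c1[Si](C)(C)C | intermediate
9 | 5-{3-[(tert-butyldimethylsilyl)oxy]propyl}-3-methoxy-2-(trimethylsilyl)phenyl N-isopropylcarbamate | COc1cc(CCCO[Si](C)(C)C(C)(C)C)cc(OC(=O)NC(C)C)c1[Si](C)(C)C | intermediate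
10 | 5-{3-[(tert-butyldimethylsilyl)oxy]propyl}-3-methoxy-2-(trimethylsilyl)phenol | COc1cc(CCCO[Si](C)(C)C(C)(C)C)cc(O)c1[Si](C)(C)C | intermediate
11 | 5-{3-[(tert-butyldimethylsilyl)oxy]propyl}-3-methoxy-2-(trimethylsilyl)phenyl trifluoromethanesulfonate | COc1cc(CCCO[Si](C)(C)C(C)(C)C)cc(OS(=O)(=O)C(F)(F)F)c1[Si](C)(C)C | intermediate
12 | 5-(3-hydroxypropyl)-3-methoxy-2-(trimethylsilyl)phenyl trifluoromethanesulfonate | COc1cc(CCCO)cc(OS(=O)(=O)C(F)(F)F)c1[Si](C)(C)C | intermediate
13 | stearoyl chloride (octadecanoyl chloride) | CCCCCCCCCCCCCCCCCC(=O)Cl | starting material
14 | 3-{3-methoxy-5-[(trifluoromethanesulfonyl)oxy]-4-(trimethylsilyl)phenyl}propyl octadecanoate | CCCCCCCCCCCCCCCCCC(=O)OCCCc1cc(OC)c([Si](C)(C)C)c(OS(=O)(=O)C(F)(F)F)c1 | intermediate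
15 | bis(pinacolato)diboron | CC1(C)OB(OC1(C)C)B1OC(C)(C)C(C)(C)O1 | starting material
16 | 3-(3-methoxy-4,5-didehydrophenyl)propyl octadecanoate (aryne) | CCCCCCCCCCCCCCCCCC(=O)OCCCC1=CC#CC(OC)=C1 | intermediate
17 | 3-[3-methoxy-4,5-bis(4,4,5,5-tetramethyl-1,3,2-dioxaborolan-2-yl)phenyl]propyl octadecanoate | CCCCCCCCCCCCCCCCCC(=O)OCCCc1cc(OC)c(B2OC(C)(C)C(C)(C)O2)c(B2OC(C)(C)C(C)(C)O2)c1 | intermediate
18 | 3-(3,4-dihydroxy-5-methoxyphenyl)propyl octadecanoate | CCCCCCCCCCCCCCCCCC(=O)OCCCc1cc(O)c(O)c(OC)c1 | target

**Step count and risk**

Total: 8 steps. Longest linear sequence: 8 steps, from 1 and 2 to 18; compounds 13 and 15 enter as purchased reagents.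

Step 7 (key step). The aryne may be consumed by oligomerisation, by platinum-mediated cyclotrimerisation or by fluoride addition before it meets the bis(boryl)platinum species. Reductive elimination at the carbon next to the methoxy group may also be slowed by crowding. Fallback, setting out from 5 and abandoning the aryne: 5 is N-silylated and lithiated as in step 3 (through 6 and 7). Aryllithium 7 is quenched with B(OMe)3 and oxidised in the same flask with H2O2/AcOH, a directed metalation–boronation–oxidation that should give 5-{3-[(tert-butyldimethylsilyl)oxy]propyl}-2-hydroxy-3-methoxyphenyl N-isopropylcarbamate F1. Camphorsulfonic acid in MeOH then removes the silyl ether to give 2-hydroxy-5-(3-hydroxypropyl)-3-methoxyphenyl N-isopropylcarbamate F2. Immobilised Candida antarctica lipase B with vinyl stearate in tert-butyl methyl ether at 45 °C acylates only the primary alcohol to give 3-{4-hydroxy-3-[(isopropylcarbamoyl)oxy]-5-methoxyphenyl}propyl octadecanoate F3. DBU and Et2NH in MeCN at 40 °C under argon cleave the carbamate, and the fallback rejoins the route at 18.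

Step 3. If N-silylation is incomplete, the carbamate is deprotonated at nitrogen and fragments to phenoxide and isocyanate. The aryllithium may also undergo an anionic carbamoyl shift on warming, or metalation may occur at the ring carbon ortho to the carbamate only. Fallback, setting out from 4 and using a tertiary carbamate that has no N–H: diethylcarbamoyl chloride and K2CO3 in MeCN at reflux give 3-{3-[(tert-butyldimethylsilyl)oxy]propyl}-5-methoxyphenyl N,N-diethylcarbamate F4. Treatment with s-BuLi/TMEDA in THF at −78 °C and then TMSCl gives 5-{3-[(tert-butyldimethylsilyl)oxy]propyl}-3-methoxy-2-(trimethylsilyl)phenyl N,N-diethylcarbamate F5. LiAlH4 in THF cleaves the carbamate reductively, and the fallback rejoins the route at 10, which is triflated with PhNTf2 and base to 11 as in the second half of step 4.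

Step 1. Oxidative addition into the electron-rich bromophenoxide may be slow, so that protodeboronation or β-hydride elimination of the alkylborane and reduction of the aryl bromide compete with coupling. Fallback, setting out from 3-hydroxy-5-methoxybenzaldehyde F6:
- Wittig olefination with ethyl (triphenylphosphoranylidene)acetate in toluene at 80 °C gives ethyl (E)-3-(3-hydroxy-5-methoxyphenyl)acrylate F7.
- Hydrogenation over Pd/C gives ethyl 3-(3-hydroxy-5-methoxyphenyl)propanoate F8.
- LiAlH4 in THF gives 3-(3-hydroxypropyl)-5-methoxyphenol F9.
- TBSCl (2.2 equiv) and imidazole in DMF give the bis-silyl ether tert-butyl{3-[3-(tert-butyldimethylsilyloxy)-5-methoxyphenyl]propoxy}dimethylsilane F10.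
- K2CO3 in MeOH at rt cleaves only the aryl silyl ether, and the fallback rejoins the route at 4.

Step 8. Hydroperoxide anion at the pH of perborate may partly cleave the stearate. The freshly released electron-rich catechol may be oxidised further to the ortho-quinone by excess oxidant or air, and the second, more crowded C–B bond may oxidise slowly. Fallback, setting out from 11 and placing the ester last: diboration of 11 under the conditions of step 7 gives tert-butyl{3-[3-methoxy-4,5-bis(4,4,5,5-tetramethyl-1,3,2-dioxaborolan-2-yl)phenyl]propoxy}dimethylsilane F11. Oxidation with NaBO3, now free of any ester and with a Na2S2O4 work-up, gives 5-{3-[(tert-butyldimethylsilyl)oxy]propyl}-3-methoxybenzene-1,2-diol F12. Camphorsulfonic acid in MeOH gives 5-(3-hydroxypropyl)-3-methoxybenzene-1,2-diol F13. Immobilised Candida antarctica lipase B with vinyl stearate in tert-butyl methyl ether acylates the primary alcohol selectively over the phenols, and the fallback rejoins the route at 18.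

**Further compounds**

F1 | step 7 | 5-{3-[(tert-butyldimethylsilyl)oxy]propyl}-2-hydroxy-3-methoxyphenyl N-isopropylcarbamate | COc1cc(CCCO[Si](C)(C)C(C)(C)C)cc(OC(=O)NC(C)C)c1O
F2 | step 7 | 2-hydroxy-5-(3-hydroxypropyl)-3-methoxyphenyl N-isopropylcarbamate | COc1cc(CCCO)cc(OC(=O)NC(C)C)c1O
F3 | step 7 | 3-{4-hydroxy-3-[(isopropylcarbamoyl)oxy]-5-methoxyphenyl}propyl octadecanoate | CCCCCCCCCCCCCCCCCC(=O)OCCCc1cc(OC)c(O)c(OC(=O)NC(C)C)c1
F4 | step 3 | 3-{3-[(tert-butyldimethylsilyl)oxy]propyl}-5-methoxyphenyl N,N-diethylcarbamate | CCN(CC)C(=O)Oc1cc(OC)cc(CCCO[Si](C)(C)C(C)(C)C)c1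
F5 | step 3 | 5-{3-[(tert-butyldimethylsilyl)oxy]propyl}-3-methoxy-2-(trimethylsilyl)phenyl N,N-diethylcarbamate | CCN(CC)C(=O)Oc1cc(CCCO[Si](C)(C)C(C)(C)C)cc(OC)c1[Si](C)(C)C
F6 | step 1 | 3-hydroxy-5-methoxybenzaldehyde | COc1cc(O)cc(C=O)c1
F7 | step 1 | ethyl (E)-3-(3-hydroxy-5-methoxyphenyl)acrylate | CCOC(=O)/C=C/c1cc(O)cc(OC)c1
F8 | step 1 | ethyl 3-(3-hydroxy-5-methoxyphenyl)propanoate | CCOC(=O)CCc1cc(O)cc(OC)c1
F9 | step 1 | 3-(3-hydroxypropyl)-5-methoxyphenol | COc1cc(O)cc(CCCO)c1
F10 | step 1 | tert-butyl{3-[3-(tert-butyldimethylsilyloxy)-5-methoxyphenyl]propoxy}dimethylsilane | COc1cc(CCCO[Si](C)(C)C(C)(C)C)cc(O[Si](C)(C)C(C)(C)C)c1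
F11 | step 8 | tert-butyl{3-[3-methoxy-4,5-bis(4,4,5,5-tetramethyl-1,3,2-dioxaborolan-2-yl)phenyl]propoxy}dimethylsilane | COc1cc(CCCO[Si](C)(C)C(C)(C)C)cc(B2OC(C)(C)C(C)(C)O2)c1B1OC(C)(C)C(C)(C)O1
F12 | step 8 | 5-{3-[(tert-butyldimethylsilyl)oxy]propyl}-3-methoxybenzene-1,2-diol | COc1cc(CCCO[Si](C)(C)C(C)(C)C)cc(O)c1O
F13 | step 8 | 5-(3-hydroxypropyl)-3-methoxybenzene-1,2-diol | COc1cc(CCCO)cc(O)c1O
A1 | alternative 1 | methyl 3-(benzyloxy)-2,4-dioxo-6-[3-(stearoyloxy)propyl]cyclohexane-1-carboxylate | CCCCCCCCCCCCCCCCCC(=O)OCCCC1CC(=O)C(OCc2ccccc2)C(=O)C1C(=O)OC
A2 | alternative 1 | (E)-7-(benzyloxy)-6-oxohept-4-en-1-yl octadecanoate | CCCCCCCCCCCCCCCCCC(=O)OCCC/C=C/C(=O)COCc1ccccc1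
A3 | alternative 1 | dimethyl malonate | COC(=O)CC(=O)OC
A4 | alternative 1 | 3-[4-(benzyloxy)-3,5-dioxocyclohexyl]propyl octadecanoate | CCCCCCCCCCCCCCCCCC(=O)OCCCC1CC(=O)C(OCc2ccccc2)C(=O)C1
A5 | alternative 2 | 2-{2-[3,4-bis(benzyloxy)-5-methoxyphenyl]-1,3-dithian-2-yl}ethyl octadecanoate | CCCCCCCCCCCCCCCCCC(=O)OCCC1(SCCCS1)c1cc(OC)c(OCc2ccccc2)c(OCc2ccccc2)c1
A6 | alternative 2 | 2-[3,4-bis(benzyloxy)-5-methoxyphenyl]-1,3-dithiane | COc1cc(C2SCCCS2)cc(OCc2ccccc2)c1OCc1ccccc1
A7 | alternative 2 | oxirane | C1CO1
A8 | alternative 2 | 3,4-dihydroxy-5-methoxybenzaldehyde | COc1cc(C=O)cc(O)c1O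
A9 | alternative 3 | 3-(3,4-di-tert-butoxy-5-hydroxyphenyl)propyl octadecanoate | CCCCCCCCCCCCCCCCCC(=O)OCCCc1cc(O)c(OC(C)(C)C)c(OC(C)(C)C)c1
A10 | alternative 3 | 3-(3-oxocyclobut-1-en-1-yl)propyl octadecanoate | CCCCCCCCCCCCCCCCCC(=O)OCCCC1=CC(=O)C1
A11 | alternative 3 | di-tert-butoxyethyne | CC(C)(C)OC#COC(C)(C)C
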